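**Retrosynthetic overview**
- The target is the ring-closed hemiketal tautomer of a (2R)-2-(2,6-dihydroxyphenyl)flavanone, so the last event is unmasking of the two B-ring phenols and spontaneous bridging (ketal ring formed last).
- The single independent stereocentre (benzylic CH, R) is set by enantioselective copper hydride 1,4-reduction of the flat, achiral flavone, which dearomatises its benzo-γ-pyrone ring (key step).
- The flavone comes from enolate C-acylation of the ring A acetophenone with 2,6-bis(methoxymethoxy)benzoyl chloride, then cyclodehydration (γ-pyrone ring).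
- The acetophenone comes from 2',4'-dihydroxy-6'-methoxyacetophenone by C-prenylation, then prenal annulation (dimethylpyran ring first); the acid chloride comes from resorcinol via MOM protection, ortho-lithiation and CO2.
- Ring order: dimethylpyran, then γ-pyrone, then its reduction to the dihydropyranone, then the bridging ketal ring.

Assumption: the drawn hemiketal is the stable ring tautomer of the open (2R)-2',6'-dihydroxyflavanone, so freeing the phenols gives it directly; the sense of induction of the ligand in step 6 is not predictable and is fixed on the first run (the antipodal ligand gives the other series).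

**Step 1**
Reactants: 1 1-(2,4-dihydroxy-6-methoxyphenyl)ethan-1-one; 2 1-bromo-3-methylbut-2-ene (prenyl bromide)
Product: 3 1-[2,4-dihydroxy-6-methoxy-3-(3-methylbut-2-en-1-yl)phenyl]ethan-1-one
Conditions: 2 (1.1 equiv), 10% aq KOH, 0 °C → rt
Reagents that add atoms: none
Why: Nuclear C-prenylation (phenolate C-alkylation) in water, where the solvated oxygens leave carbon as the nucleophile and C3, ortho to both oxygens, is the most nucleophilic ring position; the 5-prenyl and O-prenyl isomers are removed by chromatography and a moderate yield is expected.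

**Step 2**
Reactants: 3 1-[2,4-dihydroxy-6-methoxy-3-(3-methylbut-2-en-1-yl)phenyl]ethan-1-one; 4 3-methylbut-2-enal (prenal)
Product: 6 1-[7-hydroxy-5-methoxy-2,2-dimethyl-8-(3-methylbut-2-en-1-yl)-2H-chromen-6-yl]ethan-1-one, via ortho-quinone methide 5 (not isolated)
Conditions: 4 (2 equiv), pyridine, 120 °C, sealed tube
Reagents that add atoms: none
Why: Chromene annulation by aldol-type condensation at C5 (the only free ring carbon), dehydration to the ortho-quinone methide and oxa-6π electrocyclisation onto the adjacent 4-oxygen; the other neighbour of C5 carries OMe, so only the required pyran can form.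

**Step 3**
Reactants: 7 resorcinol (benzene-1,3-diol)
Product: 8 1,3-bis(methoxymethoxy)benzene
Conditions: MOMCl (2.5 equiv), i-Pr2NEt (3 equiv), CH2Cl2, 0 °C → rt
Reagents that add atoms: chloromethyl methyl ether, COCCl
Why: O-alkylation of both phenols (Williamson-type acetal formation); the MOM groups direct the lithiation, tolerate base, hydride and buffered acetic acid, and are removable without protic acid at the end.

**Step 4**
Reactants: 8 1,3-bis(methoxymethoxy)benzene
Product: 11 2,6-bis(methoxymethoxy)benzoyl chloride, via aryllithium 9 (not isolated), via lithium carboxylate 10 (not isolated)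
Conditions: n-BuLi (1.0 equiv), THF, 0 °C; CO2, −78 °C → rt; evaporate; (COCl)2 (1.1 equiv), DMF (cat.), CH2Cl2, 0 °C; used crude
Reagents that add atoms: carbon dioxide, O=C=O; oxalyl chloride, O=C(Cl)C(=O)Cl
Why: Directed ortho-metalation at C2 (flanked by both OMOM groups), carboxylation of the aryllithium, and conversion of the lithium salt to the acid chloride without free HCl, so the acetals survive.

**Step 5**
Reactants: 6 1-[7-hydroxy-5-methoxy-2,2-dimethyl-8-(3-methylbut-2-en-1-yl)-2H-chromen-6-yl]ethan-1-one; 11 2,6-bis(methoxymethoxy)benzoyl chloride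
Product: 14 2-[2,6-bis(methoxymethoxy)phenyl]-5-methoxy-8,8-dimethyl-10-(3-methylbut-2-en-1-yl)-4H,8H-pyrano[3,2-g]chromen-4-one, via dilithium dianion 12 (not isolated), via 1,3-diketone 13 (not isolated)
Conditions: LiN(SiMe3)2 (3.2 equiv), THF, −78 → −10 °C; 11 (1.1 equiv), −78 °C → rt; AcOH quench, concentrate; NaOAc, AcOH, 90 °C
Reagents that add atoms: none
Why: Crossed Claisen C-acylation of the ketone enolate in the phenoxide-enolate dianion (the Baker–Venkataraman diketone reached directly), then cyclodehydration in acetate-buffered acetic acid, which closes the γ-pyrone with the only free phenol (ring A) while sparing MOM, prenyl and chromene.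

**Step 6 (key step)**
Reactants: 14 2-[2,6-bis(methoxymethoxy)phenyl]-5-methoxy-8,8-dimethyl-10-(3-methylbut-2-en-1-yl)-4H,8H-pyrano[3,2-g]chromen-4-one
Product: 16 (2R)-2-[2,6-bis(methoxymethoxy)phenyl]-5-methoxy-8,8-dimethyl-10-(3-methylbut-2-en-1-yl)-2,3-dihydro-4H,8H-pyrano[3,2-g]chromen-4-one, via silyl enol ether 15 (not isolated)
Conditions: Cu(OAc)2 (5 mol %), (R)-DTBM-SEGPHOS (5.5 mol %), MeSiH(OMe)2 (3 equiv), toluene, no alcohol additive, 0 °C → rt; then 1 M aq HCl/THF, 0 °C, 10 min
Reagents that add atoms: none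
Why: Proposed new method: the bisphosphine-ligated monovalent copper hydride L*CuH (from Cu(OAc)2 and the silane) adds hydride to C2 of the flavone's benzo-γ-pyrone, breaking its cyclic conjugation; delivery to the Si face of C2 gives 2R, the copper enolate is trapped by the silane as silyl enol ether 15 (no proton source, so the enolate does not ring-open and the chromene and prenyl alkenes are not reduced) and mild hydrolysis gives the ketone; the closest known reaction type is the CuH-catalysed asymmetric conjugate reduction of β,β-disubstituted cyclic enones, chromones included, and the (S)-ligand is used if the (R)-ligand proves to give 2S.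

**Step 7**
Reactants: 16 (2R)-2-[2,6-bis(methoxymethoxy)phenyl]-5-methoxy-8,8-dimethyl-10-(3-methylbut-2-en-1-yl)-2,3-dihydro-4H,8H-pyrano[3,2-g]chromen-4-one
Product: 19 target CNP0170313.2 (bridged hemiketal; benzylic CH R and ketal C–OH R), via mono-MOM flavanone 17 (not isolated), via open dihydroxyflavanone 18 (not isolated)
Conditions: ZnBr2 (2.2 equiv), n-PrSH (4 equiv), CH2Cl2, 0 °C, 15 min
Reagents that add atoms: none
Why: ZnBr2-assisted thiolysis of the two aryl MOM acetals (acetal exchange, no protic acid, so the electron-rich benzylic C–O bond and C2 are not disturbed) frees the 2',6'-phenols, and one of them adds to the C4 ketone (intramolecular hemiketalisation) on the only face the (2R)-aryl group can reach, which forces the ketal carbon to be R.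

**Compound list**
1 | 1-(2,4-dihydroxy-6-methoxyphenyl)ethan-1-one | CC(=O)c1c(O)cc(O)cc1OC | starting material
2 | 1-bromo-3-methylbut-2-ene | CC(C)=CCBr | starting material
3 | 1-[2,4-dihydroxy-6-methoxy-3-(3-methylbut-2-en-1-yl)phenyl]ethan-1-one | CC(=O)c1c(O)c(CC=C(C)C)c(O)cc1OC | intermediate
4 | 3-methylbut-2-enal | CC(C)=CC=O | starting material
5 | 4-acetyl-3-hydroxy-5-methoxy-6-(3-methylbut-2-en-1-ylidene)-2-(3-methylbut-2-en-1-yl)cyclohexa-2,4-dien-1-one (ortho-quinone methide) | CC(=O)C1=C(OC)C(=CC=C(C)C)C(=O)C(CC=C(C)C)=C1O | intermediate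
6 | 1-[7-hydroxy-5-methoxy-2,2-dimethyl-8-(3-methylbut-2-en-1-yl)-2H-chromen-6-yl]ethan-1-one | CC(=O)c1c(OC)c2C=CC(C)(C)Oc2c(CC=C(C)C)c1O | intermediate
7 | resorcinol | Oc1cccc(O)c1 | starting material
8 | 1,3-bis(methoxymethoxy)benzene | COCOc1cccc(OCOC)c1 | intermediate
9 | [2,6-bis(methoxymethoxy)phenyl]lithium | [Li]c1c(OCOC)cccc1OCOC | intermediate
10 | lithium 2,6-bis(methoxymethoxy)benzoate | [Li+].[O-]C(=O)c1c(OCOC)cccc1OCOC | intermediate
11 | 2,6-bis(methoxymethoxy)benzoyl chloride | ClC(=O)c1c(OCOC)cccc1OCOC | intermediate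
12 | dilithium enolate-phenoxide of 6 | [Li+].[Li+].C=C([O-])c1c(OC)c2C=CC(C)(C)Oc2c(CC=C(C)C)c1[O-] | intermediate
13 | 1-[2,6-bis(methoxymethoxy)phenyl]-3-[7-hydroxy-5-methoxy-2,2-dimethyl-8-(3-methylbut-2-en-1-yl)-2H-chromen-6-yl]propane-1,3-dione | COCOc1cccc(OCOC)c1C(=O)CC(=O)c1c(OC)c2C=CC(C)(C)Oc2c(CC=C(C)C)c1O | intermediate
14 | 2-[2,6-bis(methoxymethoxy)phenyl]-5-methoxy-8,8-dimethyl-10-(3-methylbut-2-en-1-yl)-4H,8H-pyrano[3,2-g]chromen-4-one | COc1c2C=CC(C)(C)Oc2c(CC=C(C)C)c2OC(=CC(=O)c12)c1c(OCOC)cccc1OCOC | intermediate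
15 | (2R)-2-[2,6-bis(methoxymethoxy)phenyl]-4-{[dimethoxy(methyl)silyl]oxy}-5-methoxy-8,8-dimethyl-10-(3-methylbut-2-en-1-yl)-2H,8H-pyrano[3,2-g]chromene | COc1c2C=CC(C)(C)Oc2c(CC=C(C)C)c2O[C@H](C=C(O[Si](C)(OC)OC)c12)c1c(OCOC)cccc1OCOC | intermediate
16 | (2R)-2-[2,6-bis(methoxymethoxy)phenyl]-5-methoxy-8,8-dimethyl-10-(3-methylbut-2-en-1-yl)-2,3-dihydro-4H,8H-pyrano[3,2-g]chromen-4-one | COc1c2C=CC(C)(C)Oc2c(CC=C(C)C)c2O[C@H](CC(=O)c12)c1c(OCOC)cccc1OCOC | intermediate
17 | (2R)-2-[2-hydroxy-6-(methoxymethoxy)phenyl]-5-methoxy-8,8-dimethyl-10-(3-methylbut-2-en-1-yl)-2,3-dihydro-4H,8H-pyrano[3,2-g]chromen-4-one | COc1c2C=CC(C)(C)Oc2c(CC=C(C)C)c2O[C@H](CC(=O)c12)c1c(O)cccc1OCOC | intermediate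
18 | (2R)-2-(2,6-dihydroxyphenyl)-5-methoxy-8,8-dimethyl-10-(3-methylbut-2-en-1-yl)-2,3-dihydro-4H,8H-pyrano[3,2-g]chromen-4-one | COc1c2C=CC(C)(C)Oc2c(CC=C(C)C)c2O[C@H](CC(=O)c12)c1c(O)cccc1O | intermediate
19 | CNP0170313.2, bridged hemiketal of 18 with a 2,6-dioxabicyclo[3.3.1]nonane core (bridgehead CH R, bridgehead C–OH R) | COc1c2c(c(CC=C(C)C)c3c1[C@@]1(O)C[C@@H](O3)c3c(O)cccc3O1)OC(C)(C)C=C2 | target

**Step count**
Total: 7 steps. Longest linear sequence: 5 steps (1 → 2 → 5 → 6 → 7, or equally 3 → 4 → 5 → 6 → 7).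

**Three steps most likely to fail**

Step 6. The β-carbon is shielded on both faces by the ortho OMOM groups of a twisted aryl ring, so rate, ee and the sense of induction are all unproven. The fallback sets out from 14 and comes back at 16. Flavone 14 is reduced without induction by 1,4-hydride addition with LiBH(s-Bu)3 in THF at −78 °C to the racemic flavanone F1. F1 is then submitted to kinetic resolution by asymmetric transfer hydrogenation (Cp*RhCl[(R,R)-TsDPEN] or its antipode, HCO2H/Et3N, rt), choosing the catalyst antipode that reduces the 2S ketone to the cis-(2S,4S)-flavan-4-ol F2. Unreacted (2R)-16 is recovered by chromatography (at most 50%) and enters step 7.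

Step 5. The aroyl chloride is di-ortho-substituted, and the MOM groups must survive the cyclodehydration; if they fell off first, a B-ring phenol could close the pyrone the wrong way round. The fallback sets out from 6 (with aryllithium 9 from step 4) and comes back at 14. Acetophenone 6 is treated with NaH and CS2, then MeI, giving the α-oxoketene dithioacetal F3. On warming, the ring A phenoxide closes onto F3 with loss of methanethiolate, giving the 2-(methylsulfanyl)pyranochromenone F4, so the pyrone ring is made under basic conditions. Aryllithium 9 is transmetalated with ZnCl2 to the arylzinc chloride F5. F5 is cross-coupled with F4 using Pd(OAc)2/SPhos in THF at 50 °C (C–S oxidative addition to zerovalent palladium formed in situ, thioether Negishi-type coupling), giving flavone 14.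

Step 1. C3 against C5 against O-alkylation is only moderately selective and the yield is modest. The fallback sets out from 1 and comes back at 3. The non-chelated 4-OH of 1 is silylated (TBSCl, imidazole, CH2Cl2, 0 °C) to the 4-O-TBS ether F6. The 2-OH of F6 is O-alkylated with tert-butyl 2-methylbut-3-en-2-yl carbonate and Pd(PPh3)4 (zerovalent palladium, branched-selective allylic etherification) to the 1,1-dimethylallyl aryl ether F7. Heating F7 in toluene at 110 °C brings about the aromatic Claisen rearrangement; because the other ortho position carries the acetyl group, the prenyl group can only arrive at C3, giving the 3-prenyl 4-O-TBS phenol F8. TBAF in THF at 0 °C then gives 3.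

**Further compounds**
F1 | step 6 | rac-2-[2,6-bis(methoxymethoxy)phenyl]-5-methoxy-8,8-dimethyl-10-(3-methylbut-2-en-1-yl)-2,3-dihydro-4H,8H-pyrano[3,2-g]chromen-4-one | COc1c2C=CC(C)(C)Oc2c(CC=C(C)C)c2OC(CC(=O)c12)c1c(OCOC)cccc1OCOC
F2 | step 6 | (2S,4S)-2-[2,6-bis(methoxymethoxy)phenyl]-5-methoxy-8,8-dimethyl-10-(3-methylbut-2-en-1-yl)-3,4-dihydro-2H,8H-pyrano[3,2-g]chromen-4-ol | COc1c2C=CC(C)(C)Oc2c(CC=C(C)C)c2O[C@@H](C[C@H](O)c12)c1c(OCOC)cccc1OCOC
F3 | step 5 | 1-[7-hydroxy-5-methoxy-2,2-dimethyl-8-(3-methylbut-2-en-1-yl)-2H-chromen-6-yl]-3,3-bis(methylsulfanyl)prop-2-en-1-one | CSC(SC)=CC(=O)c1c(OC)c2C=CC(C)(C)Oc2c(CC=C(C)C)c1O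
F4 | step 5 | 5-methoxy-8,8-dimethyl-10-(3-methylbut-2-en-1-yl)-2-(methylsulfanyl)-4H,8H-pyrano[3,2-g]chromen-4-one | COc1c2C=CC(C)(C)Oc2c(CC=C(C)C)c2OC(SC)=CC(=O)c12
F5 | step 5 | [2,6-bis(methoxymethoxy)phenyl]zinc chloride | Cl[Zn]c1c(OCOC)cccc1OCOC
F6 | step 1 | 1-[4-(tert-butyldimethylsilyloxy)-2-hydroxy-6-methoxyphenyl]ethan-1-one | CC(=O)c1c(O)cc(O[Si](C)(C)C(C)(C)C)cc1OC
F7 | step 1 | 1-[4-(tert-butyldimethylsilyloxy)-2-methoxy-6-(2-methylbut-3-en-2-yloxy)phenyl]ethan-1-one | CC(=O)c1c(OC(C)(C)C=C)cc(O[Si](C)(C)C(C)(C)C)cc1OC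
F8 | step 1 | 1-[4-(tert-butyldimethylsilyloxy)-2-hydroxy-6-methoxy-3-(3-methylbut-2-en-1-yl)phenyl]ethan-1-one | CC(=O)c1c(O)c(CC=C(C)C)c(O[Si](C)(C)C(C)(C)C)cc1OC
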